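Alpha runs longer than epsilon, 10 s against 2.5 s, from the same charge.

all flasks: free monomer 0.011 M; transfer agent 0.110 mM; initiator 5 mol%; impurity 0.48 mM
- alpha: time 10 s
- epsilon: time 2.5 s

    free monomer + initiator → living end + monomer in chains (k1 = 94 M⁻¹ s⁻¹)
    free monomer + living end → monomer in chains + living end, rate k2*[living end]*[free monomer] (k2 = 430 M⁻¹ s⁻¹)
    living end + transfer agent → dead chain (k3 = 420 M⁻¹ s⁻¹)
    initiator + impurity → spent initiator A (k4 = 41000 M⁻¹ s⁻¹)
    initiator → spent initiator B (k5 = 0.081 s⁻¹)

- which of the two ends with the longer chains by the average number of monomer units in a chain (chains begun, living or dead) ("neither" if they lie within 10 %) (alpha / epsilon / neither)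
- average number of monomer units in a chain (chains begun, living or dead) at the end, alpha
- average number of monomer units in a chain (chains begun, living or dead) at the end, epsilon

Two chemists dispute this pair. The first looks at the impurity: in alpha, at the start, it uses initiator 19 times as fast as chains start, and the half-life of initiator is 0.035 s by that step against 0.670 s by chain start. Taking that step as over at once, she subtracts the impurity charged from the 0.550 mM of initiator charged and keeps 0.0700 mM of chains, the same in both flasks. Each living end adds monomer at k2[free monomer], so length grows with time: one plus that rate times the time gives 48.3 for alpha and 12.8 for epsilon.

The second chemist looks at the transfer agent. A living end grows at k2[free monomer] and dies at k3[transfer agent], so he takes the ratio of these two rates, 102, the monomer units added per chain killed. He calls this the length in both flasks, so his answer is neither.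

My own reckoning joins them. The ratio stays near its charged value, since k2 and k3 are close and [free monomer] and [transfer agent] therefore fall at nearly the same pace. Each dead chain stands for that many units, so the average length is one plus the ratio times the dead share of chains begun. The number of chains cancels. Living ends die by a pseudo-first-order loss with a half-life of 15 s at the charged [transfer agent], longer than alpha's run, so living ends should still outnumber dead chains. It comes to 37.0 % for alpha and 10.9 % for epsilon. The lengths are then 38.9 and 12.2, and alpha is longer. I count the ends as present from the first moment, so I expect both to be somewhat high.

The forecast takes the first chemist's side with its own numbers, alpha longer, 33.5 (30 to 37) and 10.5 (9.3 to 11.8), holding that “the longer run gives about three times the average length”.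

The simulation gives alpha longer, with 33.5 for alpha and 10.4 for epsilon, both below my reckoning.

In alpha at 10.0 s, dead chains are 32.1 % of chains begun, and the ratio then gives 33.9. The second chemist's region is the long run: at 100 s alpha's dead share is 89.8 % and its length 91.3, nearing his 102. A neighbour of alpha, charged with 0.0066 M of free monomer, has a ratio of 61.4 and 0.0159 mM of chains begun, fewer than alpha's 0.0817 mM. Its dead share gives 23.0, and that neighbour ends at 23.0.

The numbers of this flask are assumed.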